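**Plan**

- Retrosynthesis: the nonaene is cut at C11=C12 and C11′=C12′ (two Wittig reactions) into the C10 dialdehyde and two C15 phosphonium salts that differ only in the oxidation level at C4; both salts come from one C15 diol.
- The C15 diol is cut at C7=C8 (Horner–Wadsworth–Emmons) to a ring aldehyde, the ring aldehyde at the ring bond C1–C6, and the open chain at C4–C5 (crotylboration) into 4-methylpent-3-enal and a (Z)-crotyl boronate.
- Enabling feature: in the end ring, C1 is the gem-dimethyl carbon (a tertiary cation once C2 is protonated) and C6 is α to the exocyclic C7, which can be carried as an enol acetate. C1–C6 is therefore closed as a cation/enol-ester union, the same bond and the same C2 protonation that the carotenoid cyclase uses on the acyclic ψ end.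
- Forward: C6 aldehyde + C4 crotyl unit → acyclic enol acetate → the only ring closure (step 7) → C15 diol → hydroxy salt (one part) and, after oxidation at C4, keto salt (other part) → keto salt + C10 dialdehyde → C25 keto aldehyde → Wittig with the hydroxy salt. No ring is formed after step 7.
- Stereochemistry: C4 and C5 come from one catalytic syn-crotylboration; C6 is relayed from them in the chair cyclisation and secured by equilibration; C5′/C6′ are the same centres carried through the ring oxidation; chain geometry comes from HWE/Wittig selectivity and thermal Z→E equilibration.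

Key step: step 7

Remark: ring and chain positions carry carotenoid numbers (C1 gem-dimethyl carbon, C4 oxygenated carbon, C5 methyl-bearing carbon, C6 chain-bearing carbon, C7 first chain carbon). The all-E nonaene of the given structure is taken as the target geometry.

**Route**

Step 1
Reactants: 1 4-methylpent-3-en-1-ol
Product: 2 4-methylpent-3-enal
Conditions: Dess–Martin periodinane, NaHCO3, CH2Cl2, 0 °C; filtered, kept cold in solution and used at once
Reagents that add atoms: none
Why: Dess–Martin oxidation is neutral and fast at 0 °C, so the β,γ-unsaturated aldehyde should form without migration of the double bond into conjugation.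

Step 2
Reactants: 2 4-methylpent-3-enal; 3 (Z)-crotylboronic acid pinacol ester
Product: 5 (3S,4S)-3,7-dimethylocta-1,6-dien-4-ol, via pinacol borate ester 4 (not isolated)
Conditions: (R)-3,3′-bis(2,4,6-triisopropylphenyl)-1,1′-binaphthyl-2,2′-diyl hydrogen phosphate (5 mol%), 4 Å molecular sieves, PhMe, −30 °C; aq. NaHCO3
Reagents that add atoms: none
Why: Chiral phosphoric acid-catalysed crotylboration runs through a closed chair (Zimmerman–Traxler) transition state, so the Z-boronate should give the syn adduct while the acid selects the aldehyde face (the (R)-acid is expected to direct Re-face attack, giving 4S), and carbinol C4 and methyl-bearing C3 of 5 become ring C4 and C5.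

Step 3
Reactants: 5 (3S,4S)-3,7-dimethylocta-1,6-dien-4-ol
Product: 6 (3S,4S)-3,7-dimethylocta-1,6-dien-4-yl acetate
Conditions: Ac2O, pyridine, 4-(dimethylamino)pyridine (cat.), CH2Cl2, rt
Reagents that add atoms: acetic anhydride, CC(=O)OC(C)=O
Why: Nucleophile-catalysed acetylation turns the hydroxyl into a non-nucleophilic ester, which later cannot capture the cation as a tetrahydrofuran or form a lactol with the aldehyde.

Step 4
Reactants: 6 (3S,4S)-3,7-dimethylocta-1,6-dien-4-yl acetate
Product: 8 (3S,4S)-1-hydroxy-3,7-dimethyloct-6-en-4-yl acetate, via alkylborane 7 (not isolated)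
Conditions: 9-borabicyclo[3.3.1]nonane (9-BBN), THF, 0 °C → rt; then 30% H2O2, aq. NaOAc, 0 °C → rt
Reagents that add atoms: hydrogen peroxide, OO; 9-borabicyclo[3.3.1]nonane, B1C2CCCC1CCC2 (its boron stays only in 7)
Why: Brown hydroboration–oxidation with bulky 9-BBN is anti-Markovnikov and reacts with the monosubstituted vinyl group far faster than with the trisubstituted alkene, and the acetate-buffered peroxide spares the ester.

Step 5
Reactants: 8 (3S,4S)-1-hydroxy-3,7-dimethyloct-6-en-4-yl acetate
Product: 9 (3S,4S)-3,7-dimethyl-1-oxooct-6-en-4-yl acetate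
Conditions: Dess–Martin periodinane, NaHCO3, CH2Cl2, 0 °C → rt
Reagents that add atoms: none
Why: Dess–Martin oxidation of the primary alcohol stops at the aldehyde and leaves the acetate, the alkene and the β-stereocentre untouched.

Step 6
Reactants: 9 (3S,4S)-3,7-dimethyl-1-oxooct-6-en-4-yl acetate
Product: 10 (3S,4S)-3,7-dimethylocta-1,6-diene-1,4-diyl diacetate (E/Z mixture at the enol double bond)
Conditions: Ac2O, KOAc, Et3N, 120 °C
Reagents that add atoms: acetic anhydride, CC(=O)OC(C)=O
Why: Base-mediated enol acetate formation is the standard way to mask a citronellal-type aldehyde as a π-nucleophile; both enol geometries converge in step 7 and no stereocentre is α to the carbonyl.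

Step 7
Reactants: 10 (3S,4S)-3,7-dimethylocta-1,6-diene-1,4-diyl diacetate
Product: 12 (1S,2S,3S)-3-formyl-2,4,4-trimethylcyclohexyl acetate, via acetoxycarbenium ion 11 (not isolated)
Conditions: 85% H3PO4, PhMe, 40 °C; H2O; then 1,8-diazabicyclo[5.4.0]undec-7-ene (cat.), CH2Cl2, rt
Reagents that add atoms: water, O
Why: Protonation of the trisubstituted C1=C2 alkene at C2 gives the tertiary C1 cation, which is captured by C6 of the enol acetate through a chair transition state to give the O-acetyl oxocarbenium ion 11, hydrolysed to the aldehyde on quench. The closest known reaction type is the acid-mediated cation–olefin cyclisation of the enol acetate of citronellal to trans-2,2,6-trimethylcyclohexanecarbaldehyde. The six-membered ring closes exo with respect to the nucleophilic C6=C7 bond (only C6 enters the ring), with the cationic C1 as a ring atom. The one new stereocentre, C6, is controlled by the existing C4 and C5 centres: with 4-OAc and 5-Me equatorial the acetoxyvinyl arm also goes equatorial (trans to 5-Me), and because C6 is α to the formyl group any cis isomer should drain to the all-equatorial aldehyde by enolisation under the acid and then the amidine base. The step needs protonation of the isolated alkene and not of the enol ester, and capture of the cation by carbon and not oxygen: protonating the 1,2-disubstituted enol ester would give only a secondary acyloxycarbenium ion, the masked aldehyde cannot undergo carbonyl–ene closure to a p-menthane, and the C4 oxygen is an ester that cannot close a tetrahydrofuran.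

Step 8
Reactants: 12 (1S,2S,3S)-3-formyl-2,4,4-trimethylcyclohexyl acetate; 13 triethyl 3-methyl-4-phosphonobut-2-enoate
Product: 15 ethyl (2E,4E)-5-[(1S,2S,3S)-3-acetoxy-2,6,6-trimethylcyclohexyl]-3-methylpenta-2,4-dienoate, via lithiated phosphonate 14 (not isolated)
Conditions: 13, LiN(SiMe3)2, THF, −78 °C; then 12, −78 → 0 °C; chromatography
Reagents that add atoms: none
Why: The Horner–Wadsworth–Emmons reaction of the stabilised vinylogous phosphonate anion should give the new C7=C8 bond E, with the 2E isomer predominating and purified by chromatography; the preformed anion is too weak a base to disturb the acetate, and C6 is already in its stable configuration.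

Step 9
Reactants: 15 ethyl (2E,4E)-5-[(1S,2S,3S)-3-acetoxy-2,6,6-trimethylcyclohexyl]-3-methylpenta-2,4-dienoate
Product: 16 (1S,2S,3S)-3-[(1E,3E)-5-hydroxy-3-methylpenta-1,3-dien-1-yl]-2,4,4-trimethylcyclohexan-1-ol
Conditions: iBu2AlH (5 equiv), CH2Cl2, −78 → 0 °C; aq. KNaC4H4O6
Reagents that add atoms: none
Why: iBu2AlH reduces the dienoate 1,2 to the allylic alcohol and cleaves the acetate in the same operation, so reduction and deprotection are one step.

Step 10
Reactants: 16 (1S,2S,3S)-3-[(1E,3E)-5-hydroxy-3-methylpenta-1,3-dien-1-yl]-2,4,4-trimethylcyclohexan-1-ol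
Product: 17 {(2E,4E)-5-[(1S,2S,3S)-3-hydroxy-2,6,6-trimethylcyclohexyl]-3-methylpenta-2,4-dien-1-yl}triphenylphosphonium bromide
Conditions: PPh3·HBr, MeOH, rt; crystallisation (carried out on one part of 16)
Reagents that add atoms: triphenylphosphine hydrobromide, [Br-].c1ccc(cc1)[PH+](c1ccccc1)c1ccccc1
Why: Dienylic alcohols are converted into phosphonium salts by PPh3·HBr through the stabilised pentadienyl cation, with phosphorus bonding at the unhindered primary terminus; the secondary ring hydroxyl is inert, and crystallisation of the salt is the point at which isomeric purity should be upgraded.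

Step 11
Reactants: 16 (1S,2S,3S)-3-[(1E,3E)-5-hydroxy-3-methylpenta-1,3-dien-1-yl]-2,4,4-trimethylcyclohexan-1-ol
Product: 18 (1S,2S,3S)-3-[(1E,3E)-5-{[tert-butyl(dimethyl)silyl]oxy}-3-methylpenta-1,3-dien-1-yl]-2,4,4-trimethylcyclohexan-1-ol
Conditions: TBSCl (1.05 equiv), imidazole, CH2Cl2, −20 → 0 °C (carried out on the other part of 16)
Reagents that add atoms: tert-butyldimethylsilyl chloride, CC(C)(C)[Si](C)(C)Cl
Why: Silylation with the bulky chlorosilane should take the unhindered primary allylic hydroxyl far faster than the secondary ring hydroxyl, which is flanked by the methyl-bearing carbon.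

Step 12
Reactants: 18 (1S,2S,3S)-3-[(1E,3E)-5-{[tert-butyl(dimethyl)silyl]oxy}-3-methylpenta-1,3-dien-1-yl]-2,4,4-trimethylcyclohexan-1-ol
Product: 19 (2S,3S)-3-[(1E,3E)-5-{[tert-butyl(dimethyl)silyl]oxy}-3-methylpenta-1,3-dien-1-yl]-2,4,4-trimethylcyclohexan-1-one
Conditions: Dess–Martin periodinane, NaHCO3, CH2Cl2, 0 °C → rt
Reagents that add atoms: none
Why: Dess–Martin oxidation converts the secondary ring alcohol into the ketone under buffered conditions that spare the silyl ether and the diene; the α-methyl centre is already trans to the neighbouring side chain, its stable arrangement.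

Step 13
Reactants: 19 (2S,3S)-3-[(1E,3E)-5-{[tert-butyl(dimethyl)silyl]oxy}-3-methylpenta-1,3-dien-1-yl]-2,4,4-trimethylcyclohexan-1-one
Product: 20 {(2E,4E)-3-methyl-5-[(1S,2S)-2,6,6-trimethyl-3-oxocyclohexyl]penta-2,4-dien-1-yl}triphenylphosphonium bromide
Conditions: PPh3·HBr, MeOH, rt; crystallisation
Reagents that add atoms: triphenylphosphine hydrobromide, [Br-].c1ccc(cc1)[PH+](c1ccccc1)c1ccccc1
Why: In methanol the acidic PPh3·HBr should first methanolyse the primary allylic silyl ether and then convert the freed dienylic alcohol into the phosphonium salt through the stabilised pentadienyl cation, with phosphorus bonding at the primary terminus, while the hindered ring ketone and its trans α-methyl centre should pass unchanged.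

Step 14
Reactants: 20 {(2E,4E)-3-methyl-5-[(1S,2S)-2,6,6-trimethyl-3-oxocyclohexyl]penta-2,4-dien-1-yl}triphenylphosphonium bromide; 21 (2E,4E,6E)-2,7-dimethylocta-2,4,6-trienedial
Product: 23 (2E,4E,6E,8E,10E,12E)-2,7,11-trimethyl-13-[(1S,2S)-2,6,6-trimethyl-3-oxocyclohexyl]trideca-2,4,6,8,10,12-hexaenal, via keto ylide 22 (not isolated)
Conditions: 21 (3 equiv), NaOMe (slow addition), CH2Cl2/MeOH, 0 °C → rt; then reflux in heptane under Ar
Reagents that add atoms: none
Why: Wittig olefination with a semi-stabilised dienylic ylide, a reaction type well known for ring-keto C15 phosphonium salts and this C10 dialdehyde, in which the excess of the symmetrical dialdehyde favours mono-olefination, the conjugated aldehyde should react far faster than the hindered α-branched ring ketone, and the strained Z isomer at the new double bond should isomerise thermally to E.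

Step 15
Reactants: 23 (2E,4E,6E,8E,10E,12E)-2,7,11-trimethyl-13-[(1S,2S)-2,6,6-trimethyl-3-oxocyclohexyl]trideca-2,4,6,8,10,12-hexaenal; 17 {(2E,4E)-5-[(1S,2S,3S)-3-hydroxy-2,6,6-trimethylcyclohexyl]-3-methylpenta-2,4-dien-1-yl}triphenylphosphonium bromide
Product: 25 (4S,5S,6S,5′S,6′S)-4-hydroxy-5,6,5′,6′-tetrahydro-β,β-caroten-4′-one (all-E), via phosphorus ylide 24 (not isolated)
Conditions: 17 (1.3 equiv), NaOMe, CH2Cl2/MeOH, 0 °C → rt; then reflux in heptane under Ar; crystallisation
Reagents that add atoms: none
Why: Wittig olefination, in which the ylide should react with the conjugated aldehyde far faster than with the hindered α-branched ring ketone and thermal equilibration should give the all-E nonaene; the ring stereocentres are not touched, and C5′ is epimerisable but already in its stable trans form.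

**Compound list**

1 | 4-methylpent-3-en-1-ol | CC(C)=CCCO | starting material
2 | 4-methylpent-3-enal | CC(C)=CCC=O | intermediate
3 | 2-[(2Z)-but-2-en-1-yl]-4,4,5,5-tetramethyl-1,3,2-dioxaborolane ((Z)-crotylboronic acid pinacol ester) | C/C=C\CB1OC(C)(C)C(C)(C)O1 | starting material
4 | 2-{[(3S,4S)-3,7-dimethylocta-1,6-dien-4-yl]oxy}-4,4,5,5-tetramethyl-1,3,2-dioxaborolane | C=C[C@H](C)[C@@H](OB1OC(C)(C)C(C)(C)O1)CC=C(C)C | intermediate
5 | (3S,4S)-3,7-dimethylocta-1,6-dien-4-ol | C=C[C@H](C)[C@@H](O)CC=C(C)C | intermediate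
6 | (3S,4S)-3,7-dimethylocta-1,6-dien-4-yl acetate | C=C[C@H](C)[C@@H](OC(C)=O)CC=C(C)C | intermediate
7 | (3S,4S)-1-(9-borabicyclo[3.3.1]nonan-9-yl)-3,7-dimethyloct-6-en-4-yl acetate | C(C[C@H](C)[C@@H](OC(C)=O)CC=C(C)C)B1C2CCCC1CCC2 | intermediate
8 | (3S,4S)-1-hydroxy-3,7-dimethyloct-6-en-4-yl acetate | OCC[C@H](C)[C@@H](OC(C)=O)CC=C(C)C | intermediate
9 | (3S,4S)-3,7-dimethyl-1-oxooct-6-en-4-yl acetate | O=CC[C@H](C)[C@@H](OC(C)=O)CC=C(C)C | intermediate
10 | (3S,4S)-3,7-dimethylocta-1,6-diene-1,4-diyl diacetate (E/Z mixture at the enol double bond) | CC(=O)OC=C[C@H](C)[C@@H](OC(C)=O)CC=C(C)C | intermediate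
11 | acetyl{[(1S,2S,3S)-3-acetoxy-2,6,6-trimethylcyclohexyl]methylidene}oxonium (O-acetyl oxocarbenium ion) | CC(=O)[O+]=C[C@H]1[C@H](C)[C@@H](OC(C)=O)CCC1(C)C | intermediate
12 | (1S,2S,3S)-3-formyl-2,4,4-trimethylcyclohexyl acetate | O=C[C@H]1[C@H](C)[C@@H](OC(C)=O)CCC1(C)C | intermediate
13 | triethyl 3-methyl-4-phosphonobut-2-enoate (E shown; supplied as E/Z mixture) | CCOC(=O)/C=C(\C)CP(=O)(OCC)OCC | starting material
14 | lithium salt of 13 deprotonated at C4 | [Li+].CCOC(=O)/C=C(\C)[CH-]P(=O)(OCC)OCC | intermediate
15 | ethyl (2E,4E)-5-[(1S,2S,3S)-3-acetoxy-2,6,6-trimethylcyclohexyl]-3-methylpenta-2,4-dienoate | CCOC(=O)/C=C(\C)/C=C/[C@H]1[C@H](C)[C@@H](OC(C)=O)CCC1(C)C | intermediate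
16 | (1S,2S,3S)-3-[(1E,3E)-5-hydroxy-3-methylpenta-1,3-dien-1-yl]-2,4,4-trimethylcyclohexan-1-ol | OC/C=C(\C)/C=C/[C@H]1[C@H](C)[C@@H](O)CCC1(C)C | intermediate
17 | {(2E,4E)-5-[(1S,2S,3S)-3-hydroxy-2,6,6-trimethylcyclohexyl]-3-methylpenta-2,4-dien-1-yl}triphenylphosphonium bromide | [Br-].c1ccccc1[P+](c1ccccc1)(c1ccccc1)C/C=C(\C)/C=C/[C@H]1[C@H](C)[C@@H](O)CCC1(C)C | intermediate
18 | (1S,2S,3S)-3-[(1E,3E)-5-{[tert-butyl(dimethyl)silyl]oxy}-3-methylpenta-1,3-dien-1-yl]-2,4,4-trimethylcyclohexan-1-ol | CC(C)(C)[Si](C)(C)OC/C=C(\C)/C=C/[C@H]1[C@H](C)[C@@H](O)CCC1(C)C | intermediate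
19 | (2S,3S)-3-[(1E,3E)-5-{[tert-butyl(dimethyl)silyl]oxy}-3-methylpenta-1,3-dien-1-yl]-2,4,4-trimethylcyclohexan-1-one | CC(C)(C)[Si](C)(C)OC/C=C(\C)/C=C/[C@H]1[C@H](C)C(=O)CCC1(C)C | intermediate
20 | {(2E,4E)-3-methyl-5-[(1S,2S)-2,6,6-trimethyl-3-oxocyclohexyl]penta-2,4-dien-1-yl}triphenylphosphonium bromide | [Br-].c1ccccc1[P+](c1ccccc1)(c1ccccc1)C/C=C(\C)/C=C/[C@H]1[C@H](C)C(=O)CCC1(C)C | intermediate
21 | (2E,4E,6E)-2,7-dimethylocta-2,4,6-trienedial | O=C/C(C)=C/C=C/C=C(\C)C=O | starting material
22 | ylide of 20 | c1ccccc1[P+](c1ccccc1)(c1ccccc1)[CH-]/C=C(\C)/C=C/[C@H]1[C@H](C)C(=O)CCC1(C)C | intermediate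
23 | (2E,4E,6E,8E,10E,12E)-2,7,11-trimethyl-13-[(1S,2S)-2,6,6-trimethyl-3-oxocyclohexyl]trideca-2,4,6,8,10,12-hexaenal | O=C/C(C)=C/C=C/C=C(C)/C=C/C=C(C)/C=C/[C@H]1[C@H](C)C(=O)CCC1(C)C | intermediate
24 | ylide of 17 | c1ccccc1[P+](c1ccccc1)(c1ccccc1)[CH-]/C=C(\C)/C=C/[C@H]1[C@H](C)[C@@H](O)CCC1(C)C | intermediate
25 | (4S,5S,6S,5′S,6′S)-4-hydroxy-5,6,5′,6′-tetrahydro-β,β-caroten-4′-one (all-E) | CC(/C=C/C=C(C)/C=C/[C@H]1[C@H](C)[C@@H](O)CCC1(C)C)=C\C=C\C=C(C)\C=C\C=C(C)\C=C\[C@H]1[C@H](C)C(=O)CCC1(C)C | target

**Summary**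

Total step count: 15. Longest linear sequence: 14 steps (steps 1–9 and 11–15, 1 → 16 → 20 → 23 → 25); salt 17 is made from 16 in step 10 and enters in step 15.

**Steps most likely to fail**

Step 7. The acid may protonate the enol acetate instead of the isolated alkene, which would lead to Prins-type closure between C7 and C2 or to plain hydrolysis. The tertiary cation may also lose a proton or undergo hydride shifts before it is captured. The fallback sets out from 8 and comes back at 12. It preforms the electrophile and uses a stronger nucleophile, so that no Brønsted acid meets the enol derivative. Markovnikov addition of dry HCl to the trisubstituted alkene of 8 (CH2Cl2, −30 °C) should give the tertiary chloride (3S,4S)-7-chloro-1-hydroxy-3,7-dimethyloctan-4-yl acetate F1. Dess–Martin oxidation should give the chloro aldehyde (3S,4S)-7-chloro-3,7-dimethyl-1-oxooctan-4-yl acetate F2. TBSOTf and Et3N should convert it into the silyl enol ether (3S,4S)-1-[(tert-butyldimethylsilyl)oxy]-7-chloro-3,7-dimethyloct-1-en-4-yl acetate F3. TiCl4 (CH2Cl2, −78 °C) then ionises the chloride and the silyl enol ether alkylates it intramolecularly (Lewis acid-mediated α-tert-alkylation of a silyl enol ether). Aqueous work-up and the same amidine equilibration should give 12.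

Step 2. Enantioselectivity may erode with an unbranched aliphatic aldehyde, and the β,γ-double bond of 2 may migrate into conjugation before the aldehyde is trapped. The fallback sets out from 2 and comes back at 9, so steps 3 to 5 are not needed. It is a reagent-controlled Hoppe homoaldol reaction followed by inversion at the carbinol. (E)-But-2-en-1-ol and N,N-diisopropylcarbamoyl chloride (pyridine) give (E)-but-2-en-1-yl N,N-diisopropylcarbamate F4. Lithiation with n-BuLi/(−)-sparteine (pentane/cyclohexane, −78 °C, resolution by crystallisation of the lithio compound), exchange with Ti(OiPr)4 and addition of 2 should give the anti adduct (1Z,3S,4R)-4-hydroxy-3,7-dimethylocta-1,6-dien-1-yl N,N-diisopropylcarbamate F5; the sparteine antipode fixes the absolute sense. A Mitsunobu reaction with AcOH (PPh3, diisopropyl azodicarboxylate) inverts C4 and installs the ester, giving (1Z,3S,4S)-4-acetoxy-3,7-dimethylocta-1,6-dien-1-yl N,N-diisopropylcarbamate F6. Acid methanolysis of the enol carbamate (MeSO3H, MeOH) should give the dimethyl acetal (3S,4S)-1,1-dimethoxy-3,7-dimethyloct-6-en-4-yl acetate F7, which pyridinium p-toluenesulfonate in wet acetone hydrolyses to 9.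

Step 14. The keto ylide may condense with the ring ketone of a second molecule, and the base may enolise the ketone, before the dialdehyde is olefinated. The fallback sets out from 17 and comes back at 23. It keeps the ketone out of the first Wittig reaction by oxidising the ring alcohol only after the chain is extended, so steps 11 to 13 are not needed. A Wittig reaction of 17 with excess 21 (NaOMe, CH2Cl2/MeOH, then heptane reflux) should give the hydroxy aldehyde (2E,4E,6E,8E,10E,12E)-13-[(1S,2S,3S)-3-hydroxy-2,6,6-trimethylcyclohexyl]-2,7,11-trimethyltrideca-2,4,6,8,10,12-hexaenal F8. Dess–Martin oxidation of its ring alcohol (NaHCO3, CH2Cl2, 0 °C, dark, Ar) should give 23.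

**Further compounds**

F1 | step 7 | (3S,4S)-7-chloro-1-hydroxy-3,7-dimethyloctan-4-yl acetate | OCC[C@H](C)[C@@H](OC(C)=O)CCC(C)(C)Cl
F2 | step 7 | (3S,4S)-7-chloro-3,7-dimethyl-1-oxooctan-4-yl acetate | O=CC[C@H](C)[C@@H](OC(C)=O)CCC(C)(C)Cl
F3 | step 7 | (3S,4S)-1-[(tert-butyldimethylsilyl)oxy]-7-chloro-3,7-dimethyloct-1-en-4-yl acetate (E/Z mixture) | CC(C)(C)[Si](C)(C)OC=C[C@H](C)[C@@H](OC(C)=O)CCC(C)(C)Cl
F4 | step 2 | (E)-but-2-en-1-yl N,N-diisopropylcarbamate | C/C=C/COC(=O)N(C(C)C)C(C)C
F5 | step 2 | (1Z,3S,4R)-4-hydroxy-3,7-dimethylocta-1,6-dien-1-yl N,N-diisopropylcarbamate | CC(C)N(C(C)C)C(=O)O/C=C\[C@H](C)[C@H](O)CC=C(C)C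
F6 | step 2 | (1Z,3S,4S)-4-acetoxy-3,7-dimethylocta-1,6-dien-1-yl N,N-diisopropylcarbamate | CC(C)N(C(C)C)C(=O)O/C=C\[C@H](C)[C@@H](OC(C)=O)CC=C(C)C
F7 | step 2 | (3S,4S)-1,1-dimethoxy-3,7-dimethyloct-6-en-4-yl acetate | COC(OC)C[C@H](C)[C@@H](OC(C)=O)CC=C(C)C
F8 | step 14 | (2E,4E,6E,8E,10E,12E)-13-[(1S,2S,3S)-3-hydroxy-2,6,6-trimethylcyclohexyl]-2,7,11-trimethyltrideca-2,4,6,8,10,12-hexaenal | O=C/C(C)=C/C=C/C=C(C)/C=C/C=C(C)/C=C/[C@H]1[C@H](C)[C@@H](O)CCC1(C)C
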